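I began with the easy step: at the last reading of each earlier run I added up the fraction of the charge in the pairs D and G and the fraction in the singles E and L.

| flask | Z | remark | time |
|---|---|---|---|
| ochre | 0.034 M | run made earlier |  |
| teal | 0.075 M | run made earlier |  |
| oak | 0.050 M |  | 5.0 min |
| cedar | 0.050 M |  | 6.0 min |

| run | time / min | L / % | E / % | D / % | G / % | Z / % |
|---|---|---|---|---|---|---|
| ochre | 0.500 | 9.1 | 18.8 | 15.2 | 11.7 | 29.8 |
| ochre | 1.00 | 7.6 | 31.6 | 22.7 | 11.4 | 16.0 |
| ochre | 1.50 | 7.6 | 37.2 | 26.0 | 11.5 | 9.9 |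
| ochre | 2.50 | 9.2 | 45.2 | 28.0 | 13.2 | 4.4 |
| ochre | 3.00 | 8.0 | 47.9 | 30.7 | 12.8 | 1.8 |
| ochre | 4.00 | 9.9 | 46.9 | 30.6 | 13.1 | 1.8 |
| teal | 0.200 | 7.2 | 7.7 | 10.6 | 13.3 | 44.0 |
| teal | 0.667 | 5.8 | 17.6 | 24.2 | 19.7 | 20.3 |
| teal | 1.00 | 3.9 | 22.7 | 31.6 | 21.9 | 12.6 |
| teal | 1.50 | 4.7 | 28.3 | 33.1 | 22.8 | 8.6 |
| teal | 2.50 | 5.4 | 31.2 | 36.6 | 23.4 | 2.5 |
| teal | 3.00 | 5.2 | 31.8 | 39.1 | 23.3 | 1.1 |
| teal | 4.00 | 6.6 | 32.2 | 37.5 | 21.3 | 0.8 |

(scatter of a reading: 1 percentage point)

- percent here means Z units held: one G or D counts as two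

* which of these there is most of at the end, counted by the Z in it, oak (E / G / L / D)
* which of these there is most of at the end, counted by the Z in it, cedar (E / G / L / D)
* how much there is at the end of the one of these that leads, in percent of the Z charged: oak
* how much there is at the end of the one of these that leads, in percent of the Z charged: cedar

The paired-to-single ratio was 0.769 in ochre and 1.52 in teal. I supposed that a route taking two partners gains on a route taking one in step with the charge, so I divided each ratio by its charge and got 22.6 M⁻¹ and 20.2 M⁻¹. Their mean, 21.4 M⁻¹, is a selectivity factor. Multiplied by the charge of oak and cedar it gave N = 1.07, the pairing number, which is the fraction of the charge ending paired per fraction ending single.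

So I reckoned the fraction left single at 0.483. E made up 0.828 of the singles, averaged over the last readings of the two runs, which put E at 40.0% in oak and cedar. With D's share of the pairs taken from ochre's last reading, I put D at 36.2%, less than E.

Was one number enough? From ochre to teal the charge rose by a factor of 2.21 and the ratio by a factor of 1.98, which is close but lower. Using each run's factor by itself, my estimate of E ran from 38.8% to 41.2%.

The forecast said E in both flasks, at 40% in oak and 40% in cedar, within 37.5% to 42.5%, and that “E leads narrowly”. The flasks gave E at 41.2% in oak and E at 41.3% in cedar.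

    Z + L → D (k = 1.80 M⁻¹ s⁻¹)
    L ⇌ E (K = 6.60, k = 0.0920 s⁻¹)
    2 Z → G (k = 0.180 M⁻¹ s⁻¹)
    Z ⇌ Q (K = 0.450, k = 0.0730 s⁻¹)
    Z → L (k = 0.0230 s⁻¹)

Oak's own N came to 1.10. A further flask like cedar, charged at 0.20 M, has N = 4.28 by my factor, which puts E at 15.7%; that flask gave 17.2%, with D leading. Oak had nearly come to rest by 5.00 min: Z and the intermediate Q together still held 0.217% of the charge. Left until 50.0 min, oak showed E at 41.4%, a gain of 0.20 percentage points.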